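**Strategy.** The acyloin bond C1(=O)–C6H(O-acyl) of the cyclohexenone ring is read as the oxidised form of an enol ether double bond C1=C6. Ring-closing metathesis between a 2-ethoxy-1,3-diene terminus (C1) and a vinyl group (C6) of an acyclic triene closes the six-membered ring by forming C1–C6 and delivers the cross-conjugated dienol ether of the target enone. Epoxidation anti to the cis C4/C5 substituents then sets C6. The triene takes C4 and C5 from one asymmetric γ-isopropylallylboration of an ynal, and its Z-C2=C3 geometry from hydroalumination–iodination and Stille coupling.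

Key step: step 6

Remark (numbering): ring atoms are C1 (ketone), C2 (bears C7H2OH), C3 (=CH), C4 (O-isobutyryl), C5 (isopropyl), C6 (O-acyl); the same numbers are used for the corresponding atoms of every intermediate.
Assumption: diisopinocampheylboranes derived from (−)-α-pinene add to the Re face of the aldehyde, the established sense of this reagent class; this facial sense fixes the absolute configuration of the whole route.

Step 1
Reactants: 1 tert-butyldimethyl(prop-2-yn-1-yloxy)silane
Product: 4 4-[(tert-butyldimethylsilyl)oxy]but-2-ynal, via lithium acetylide 2 (not isolated), via lithium hemiaminal alkoxide 3 (not isolated)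
Conditions: n-BuLi, THF, −78 °C; DMF, −78 °C to rt; reverse quench into cold aq. KH2PO4/MTBE
Reagents that add atoms: N,N-dimethylformamide, CN(C)C=O
Why: Lithiation of the terminal alkyne and formylation of the acetylide with DMF should give the ynal (C4, C3, C2, C7), the buffered reverse quench collapsing the hemiaminal alkoxide without conjugate addition of dimethylamine.

Step 2
Reactants: 4 4-[(tert-butyldimethylsilyl)oxy]but-2-ynal; 5 (E)-4-methylpent-2-ene
Product: 10 (4R,5R)-1-[(tert-butyldimethylsilyl)oxy]-5-(propan-2-yl)hept-6-en-2-yn-4-ol, via allylpotassium 6 (not isolated), via potassium borate complex 7 (not isolated), via allylborane 8 (not isolated), via borinate ester 9 (not isolated)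
Conditions: 5, KOt-Bu, n-BuLi, THF, −78 to −45 °C; (+)-Ipc2BOMe [from (−)-α-pinene], −78 °C; BF3·OEt2; 4, −78 °C; NaOH, H2O2, 0 °C to rt
Reagents that add atoms: none
Why: Brown allylboration with a γ-substituted allyl group: Schlosser metalation of 5 at its methyl group and borylation give the (E)-allylborane 8, which should add to 4 through a Zimmerman–Traxler chair, the E geometry giving the 4,5-anti relation and the isopinocampheyl groups directing attack to the Re face, so that C4 (R) and C5 (R) are set in one event.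

Step 3
Reactants: 10 (4R,5R)-1-[(tert-butyldimethylsilyl)oxy]-5-(propan-2-yl)hept-6-en-2-yn-4-ol
Product: 12 (2Z,4R,5R)-1-[(tert-butyldimethylsilyl)oxy]-2-iodo-5-(propan-2-yl)hepta-2,6-dien-4-ol, via cyclic alkenylalanate 11 (not isolated)
Conditions: NaAlH2(OCH2CH2OMe)2, THF, 0 °C; EtOAc; I2, THF, −78 °C; aq. potassium sodium tartrate/Na2S2O3
Reagents that add atoms: iodine, II
Why: Hydroxyl-directed trans-hydroalumination of the propargylic alcohol (hydride to C3, aluminium to C2 in a five-membered alanate) and iodinolysis with retention should place iodine on C2 cis to C4, the Z geometry the ring needs, low temperature suppressing β-elimination of the C7 silyloxy group.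

Step 4
Reactants: 12 (2Z,4R,5R)-1-[(tert-butyldimethylsilyl)oxy]-2-iodo-5-(propan-2-yl)hepta-2,6-dien-4-ol
Product: 13 (2Z,4R,5R)-1-[(tert-butyldimethylsilyl)oxy]-2-iodo-5-(propan-2-yl)hepta-2,6-dien-4-yl 2-methylpropanoate
Conditions: (i-PrCO)2O, Et3N, DMAP (cat.), CH2Cl2, 0 °C to rt
Reagents that add atoms: isobutyric anhydride, CC(C)C(=O)OC(=O)C(C)C
Why: DMAP-catalysed acylation of the only free hydroxyl installs the C4 isobutyrate of the target early and removes the hydroxyl that could otherwise add to the enol ether made next.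

Step 5
Reactants: 13 (2Z,4R,5R)-1-[(tert-butyldimethylsilyl)oxy]-2-iodo-5-(propan-2-yl)hepta-2,6-dien-4-yl 2-methylpropanoate; 14 tributyl(1-ethoxyethenyl)stannane
Product: 15 (3Z,5R,6R)-3-{[(tert-butyldimethylsilyl)oxy]methyl}-2-ethoxy-6-(propan-2-yl)octa-1,3,7-trien-5-yl 2-methylpropanoate
Conditions: Pd(PPh3)4 (5 mol%), CuI (10 mol%), DMF, 45 °C; Et3N-buffered work-up
Reagents that add atoms: none
Why: Stille coupling of the alkenyl iodide with the α-ethoxyvinylstannane should proceed with retention of the C2=C3 geometry and bring in C1 as an enol ether (masked ketone), oxidative addition to the C–I bond being much faster than ionisation of the hindered allylic ester.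

Step 6
Reactants: 15 (3Z,5R,6R)-3-{[(tert-butyldimethylsilyl)oxy]methyl}-2-ethoxy-6-(propan-2-yl)octa-1,3,7-trien-5-yl 2-methylpropanoate
Product: 16 (1R,6R)-3-{[(tert-butyldimethylsilyl)oxy]methyl}-4-ethoxy-6-(propan-2-yl)cyclohexa-2,4-dien-1-yl 2-methylpropanoate
Conditions: second-generation Grubbs catalyst RuCl2(=CHPh)(H2IMes)(PCy3) (10 mol%), toluene (2 mM), 60 °C, Ar sparge
Reagents that add atoms: none
Why: Olefin metathesis by the Chauvin mechanism: the ruthenium benzylidene should initiate at the only monosubstituted alkene (the C6 vinyl group), and the resulting alkylidene then undergoes intramolecular [2+2] cycloaddition and cycloreversion with the 1,1-disubstituted ethoxyvinyl terminus, forming C1=C6 and releasing ethene. The closest known reaction type is the ring-closing metathesis of acyclic alkyl and silyl enol ethers with terminal olefins to cyclic enol ethers. The six-membered carbocycle closes through a ruthenacyclobutane as an endocyclic C1=C6 double bond; the only alternative, a four-membered ring through the trisubstituted C2=C3 alkene, is strained and that alkene is unreactive. No stereocentre is created: C4 and C5 pass through untouched and C6 is set in step 7 under their control. The step needs initiation at C6 instead of at the electron-rich enol ether (which would give an inert alkoxycarbene) and cyclisation instead of oligomerisation. These are secured by the accessibility of the vinyl group, by the Z geometry of C2=C3 that holds C1 and the C4–C5–C6 arm on the same side, and by high dilution with removal of ethene.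

Step 7
Reactants: 16 (1R,6R)-3-{[(tert-butyldimethylsilyl)oxy]methyl}-4-ethoxy-6-(propan-2-yl)cyclohexa-2,4-dien-1-yl 2-methylpropanoate
Product: 18 (1S,5R,6R)-3-{[(tert-butyldimethylsilyl)oxy]methyl}-5-hydroxy-4-oxo-6-(propan-2-yl)cyclohex-2-en-1-yl 2-methylpropanoate, via ethoxy epoxide 17 (not isolated)
Conditions: DMDO, acetone/CH2Cl2, −78 to −30 °C; then THF/aq. pH 7 phosphate buffer, 0 °C
Reagents that add atoms: dimethyldioxirane, CC1(C)OO1; water, O
Why: Rubottom-type oxidation of the cross-conjugated dienol ether: epoxidation should occur at the most electron-rich C1=C6 bond from the ring face opposite the cis-disposed C5 isopropyl and C4 isobutyryloxy groups (substrate control), and neutral hydrolysis of the ethoxy epoxide unveils the C1 ketone and the C6 hydroxyl trans to isopropyl.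

Step 8
Reactants: 19 [(tert-butyldimethylsilyl)oxy]acetaldehyde; 20 ethyl 2-(triphenylphosphoranylidene)propanoate
Product: 21 ethyl (2E)-4-[(tert-butyldimethylsilyl)oxy]-2-methylbut-2-enoate
Conditions: CH2Cl2, rt
Reagents that add atoms: none
Why: Wittig olefination with a stabilised α-methyl ylide should give the (E)-trisubstituted enoate.

Step 9
Reactants: 21 ethyl (2E)-4-[(tert-butyldimethylsilyl)oxy]-2-methylbut-2-enoate
Product: 23 (2E)-4-[(tert-butyldimethylsilyl)oxy]-2-methylbut-2-enoic acid, via lithium carboxylate 22 (not isolated)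
Conditions: LiOH·H2O, THF/H2O, rt; 1 M HCl to pH 4, 0 °C
Reagents that add atoms: lithium hydroxide, [Li+].[OH-]
Why: Saponification of the ethyl ester, the primary silyl ether and the E-alkene being stable to aqueous LiOH and brief mild acidification.

Step 10
Reactants: 18 (1S,5R,6R)-3-{[(tert-butyldimethylsilyl)oxy]methyl}-5-hydroxy-4-oxo-6-(propan-2-yl)cyclohex-2-en-1-yl 2-methylpropanoate; 23 (2E)-4-[(tert-butyldimethylsilyl)oxy]-2-methylbut-2-enoic acid
Product: 25 (1R,5S,6S)-3-{[(tert-butyldimethylsilyl)oxy]methyl}-5-[(2-methylpropanoyl)oxy]-2-oxo-6-(propan-2-yl)cyclohex-3-en-1-yl (2E)-4-[(tert-butyldimethylsilyl)oxy]-2-methylbut-2-enoate, via mixed anhydride 24 (not isolated)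
Conditions: 23, 2,4,6-trichlorobenzoyl chloride, Et3N, toluene, rt; then 18, DMAP, toluene, 0 °C to rt
Reagents that add atoms: none
Why: Yamaguchi esterification through the mixed anhydride should acylate the hindered α-ketol hydroxyl under mildly basic conditions; C6 already holds its thermodynamically preferred equatorial position trans to isopropyl, so it is not at risk.

Step 11
Reactants: 25 (1R,5S,6S)-3-{[(tert-butyldimethylsilyl)oxy]methyl}-5-[(2-methylpropanoyl)oxy]-2-oxo-6-(propan-2-yl)cyclohex-3-en-1-yl (2E)-4-[(tert-butyldimethylsilyl)oxy]-2-methylbut-2-enoate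
Product: 26 (1R,5S,6S)-3-(hydroxymethyl)-5-[(2-methylpropanoyl)oxy]-2-oxo-6-(propan-2-yl)cyclohex-3-en-1-yl (2E)-4-hydroxy-2-methylbut-2-enoate
Conditions: HF·pyridine, pyridine, THF, 0 °C to rt
Reagents that add atoms: none
Why: Buffered fluoride cleavage of both primary allylic silyl ethers under non-basic conditions should avoid acyl migration, elimination of the C4 ester and aromatisation.

**Compound list**

1 | tert-butyldimethyl(prop-2-yn-1-yloxy)silane | C#CCO[Si](C)(C)C(C)(C)C | starting material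
2 | {3-[(tert-butyldimethylsilyl)oxy]prop-1-yn-1-yl}lithium | [Li]C#CCO[Si](C)(C)C(C)(C)C | intermediate
3 | lithium 4-[(tert-butyldimethylsilyl)oxy]-1-(dimethylamino)but-2-yn-1-olate | [Li]OC(N(C)C)C#CCO[Si](C)(C)C(C)(C)C | intermediate
4 | 4-[(tert-butyldimethylsilyl)oxy]but-2-ynal | O=CC#CCO[Si](C)(C)C(C)(C)C | intermediate
5 | (E)-4-methylpent-2-ene | C/C=C/C(C)C | starting material
6 | (E)-(4-methylpent-2-en-1-yl)potassium | [K]C/C=C/C(C)C | intermediate
7 | potassium methoxy[(E)-4-methylpent-2-en-1-yl]bis(isopinocampheyl)borate, isopinocampheyl groups from (−)-α-pinene | [K+].CO[B-](C/C=C/C(C)C)([C@H]1C[C@H]2C[C@@H]([C@@H]1C)C2(C)C)[C@H]1C[C@H]2C[C@@H]([C@@H]1C)C2(C)C | intermediate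
8 | [(E)-4-methylpent-2-en-1-yl]bis(isopinocampheyl)borane | CC(C)/C=C/CB([C@H]1C[C@H]2C[C@@H]([C@@H]1C)C2(C)C)[C@H]1C[C@H]2C[C@@H]([C@@H]1C)C2(C)C | intermediate
9 | bis(isopinocampheyl)borinate ester of 10 (O-boryl adduct) | CC(C)(C)[Si](C)(C)OCC#C[C@H](OB([C@H]1C[C@H]2C[C@@H]([C@@H]1C)C2(C)C)[C@H]1C[C@H]2C[C@@H]([C@@H]1C)C2(C)C)[C@@H](C=C)C(C)C | intermediate
10 | (4R,5R)-1-[(tert-butyldimethylsilyl)oxy]-5-(propan-2-yl)hept-6-en-2-yn-4-ol | CC(C)(C)[Si](C)(C)OCC#C[C@H](O)[C@@H](C=C)C(C)C | intermediate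
11 | sodium alkenylalanate (five-membered O–Al–C2=C3–C4 ring, two 2-methoxyethoxy ligands on aluminium) | [Na+].COCCO[Al-]1(OCCOC)O[C@@H](C=C1CO[Si](C)(C)C(C)(C)C)[C@@H](C=C)C(C)C | intermediate
12 | (2Z,4R,5R)-1-[(tert-butyldimethylsilyl)oxy]-2-iodo-5-(propan-2-yl)hepta-2,6-dien-4-ol | CC(C)(C)[Si](C)(C)OC/C(I)=C/[C@H](O)[C@@H](C=C)C(C)C | intermediate
13 | (2Z,4R,5R)-1-[(tert-butyldimethylsilyl)oxy]-2-iodo-5-(propan-2-yl)hepta-2,6-dien-4-yl 2-methylpropanoate | CC(C)(C)[Si](C)(C)OC/C(I)=C/[C@H](OC(=O)C(C)C)[C@@H](C=C)C(C)C | intermediate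
14 | tributyl(1-ethoxyethenyl)stannane | CCCC[Sn](CCCC)(CCCC)C(=C)OCC | starting material
15 | (3Z,5R,6R)-3-{[(tert-butyldimethylsilyl)oxy]methyl}-2-ethoxy-6-(propan-2-yl)octa-1,3,7-trien-5-yl 2-methylpropanoate | CC(C)(C)[Si](C)(C)OC/C(C(=C)OCC)=C/[C@H](OC(=O)C(C)C)[C@@H](C=C)C(C)C | intermediate
16 | (1R,6R)-3-{[(tert-butyldimethylsilyl)oxy]methyl}-4-ethoxy-6-(propan-2-yl)cyclohexa-2,4-dien-1-yl 2-methylpropanoate | C1=C(OCC)C(CO[Si](C)(C)C(C)(C)C)=C[C@H](OC(=O)C(C)C)[C@@H]1C(C)C | intermediate
17 | C1/C6 epoxide of 16 (1-ethoxy-7-oxabicyclo[4.1.0]hept-4-ene; epoxide oxygen trans to the isopropyl and isobutyryloxy groups) | CCO[C@@]12O[C@@H]1[C@@H](C(C)C)[C@@H](OC(=O)C(C)C)C=C2CO[Si](C)(C)C(C)(C)C | intermediate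
18 | (1S,5R,6R)-3-{[(tert-butyldimethylsilyl)oxy]methyl}-5-hydroxy-4-oxo-6-(propan-2-yl)cyclohex-2-en-1-yl 2-methylpropanoate | O[C@H]1C(=O)C(CO[Si](C)(C)C(C)(C)C)=C[C@H](OC(=O)C(C)C)[C@@H]1C(C)C | intermediate
19 | [(tert-butyldimethylsilyl)oxy]acetaldehyde | O=CCO[Si](C)(C)C(C)(C)C | starting material
20 | ethyl 2-(triphenylphosphoranylidene)propanoate | CCOC(=O)C(C)=P(c1ccccc1)(c1ccccc1)c1ccccc1 | starting material
21 | ethyl (2E)-4-[(tert-butyldimethylsilyl)oxy]-2-methylbut-2-enoate | C/C(=C\CO[Si](C)(C)C(C)(C)C)C(=O)OCC | intermediate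
22 | lithium (2E)-4-[(tert-butyldimethylsilyl)oxy]-2-methylbut-2-enoate | [Li+].C/C(=C\CO[Si](C)(C)C(C)(C)C)C(=O)[O-] | intermediate
23 | (2E)-4-[(tert-butyldimethylsilyl)oxy]-2-methylbut-2-enoic acid | C/C(=C\CO[Si](C)(C)C(C)(C)C)C(=O)O | intermediate
24 | mixed anhydride of 23 with 2,4,6-trichlorobenzoic acid | C/C(=C\CO[Si](C)(C)C(C)(C)C)C(=O)OC(=O)c1c(Cl)cc(Cl)cc1Cl | intermediate
25 | (1R,5S,6S)-3-{[(tert-butyldimethylsilyl)oxy]methyl}-5-[(2-methylpropanoyl)oxy]-2-oxo-6-(propan-2-yl)cyclohex-3-en-1-yl (2E)-4-[(tert-butyldimethylsilyl)oxy]-2-methylbut-2-enoate | C/C(=C\CO[Si](C)(C)C(C)(C)C)C(=O)O[C@H]1C(=O)C(CO[Si](C)(C)C(C)(C)C)=C[C@H](OC(=O)C(C)C)[C@@H]1C(C)C | intermediate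
26 | (1R,5S,6S)-3-(hydroxymethyl)-5-[(2-methylpropanoyl)oxy]-2-oxo-6-(propan-2-yl)cyclohex-3-en-1-yl (2E)-4-hydroxy-2-methylbut-2-enoate | C/C(=C\CO)C(=O)O[C@H]1C(=O)C(CO)=C[C@H](OC(=O)C(C)C)[C@@H]1C(C)C | target

**Step count.** Total: 11 steps. Longest linear sequence: 9 steps (steps 1–7, 10, 11, from compound 1).

**Steps most likely to fail, each with a fallback**

Step 6 (ring-closing metathesis). The ruthenium may be trapped by the electron-rich enol ether as an unreactive alkoxycarbene, intermolecular metathesis may compete, or the dienyl allylic ester may lose isobutyric acid with aromatisation. The fallback closes the same C1–C6 bond by acyl-anion chemistry; it sets out from 12 and returns at 25. Silylation of 12 (Et3SiCl, imidazole, DMF) should give the triethylsilyl ether F1. Iodine–lithium exchange (t-BuLi, Et2O, −78 °C) and trapping with DMF should give the Z-enal F2. Cleavage of the terminal vinyl group (OsO4 cat., NaIO4, 2,6-lutidine, dioxane/H2O) should give the dialdehyde F3. An intramolecular cross-benzoin reaction under N-heterocyclic carbene catalysis (3-benzyl-5-(2-hydroxyethyl)-4-methylthiazolium chloride, Et3N, THF) would then form C1–C6 and give the ketol F4. Yamaguchi esterification with 23 should give the ester F5, and PPTS in MeOH at 0 °C should remove the triethylsilyl group to give the C4 alcohol F6. Isobutyryl chloride with pyridine and DMAP then rejoins the route at 25.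

Step 7 (oxidation of the dienol ether). Facial discrimination in the epoxidation may be insufficient, or the allylic ester may ionise during the hydrolytic opening and the ring aromatise. The fallback sets out from 16 and returns at 18. Mild hydrolysis (PPTS, acetone/H2O, 0 °C) should give the C6-methylene enone F7. Its kinetic lithium enolate (LiN(SiMe3)2, THF, −78 °C) would then be hydroxylated with 3-phenyl-2-(phenylsulfonyl)oxaziridine on the face opposite the isopropyl group, giving 18.

Step 2 (allylboration). Torsional isomerisation of the allylpotassium would erode the anti selectivity, and facial control may be weak with the slender alkynyl aldehyde. The fallback moves stereocontrol to a chiral Brønsted acid catalyst and a configurationally stable allylboronate; it sets out from 4 and returns at 10. Hydroboration of 3-methylbut-1-yne with pinacolborane (Cp2Zr(H)Cl cat.) should give the alkenylboronate F8. Matteson homologation (BrCH2Cl, n-BuLi, THF, −78 °C to rt) should give the (E)-allylboronate F9. Addition of F9 to 4 under catalysis by (R)-3,3'-bis(2,4,6-triisopropylphenyl)-1,1'-binaphthyl-2,2'-diyl hydrogen phosphate (toluene, −30 °C) should give the O-boryl adduct F10, which is hydrolysed on work-up to 10.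

**Further compounds**

F1 | step 6 | triethylsilyl ether of 12, (2Z,4R,5R)-1-[(tert-butyldimethylsilyl)oxy]-2-iodo-5-(propan-2-yl)-4-[(triethylsilyl)oxy]hepta-2,6-diene | CC(C)(C)[Si](C)(C)OC/C(I)=C/[C@H](O[Si](CC)(CC)CC)[C@@H](C=C)C(C)C
F2 | step 6 | (2Z,4R,5R)-2-{[(tert-butyldimethylsilyl)oxy]methyl}-5-(propan-2-yl)-4-[(triethylsilyl)oxy]hepta-2,6-dienal | CC(C)(C)[Si](C)(C)OC/C(C=O)=C/[C@H](O[Si](CC)(CC)CC)[C@@H](C=C)C(C)C
F3 | step 6 | (2Z,4S,5S)-2-{[(tert-butyldimethylsilyl)oxy]methyl}-5-(propan-2-yl)-4-[(triethylsilyl)oxy]hex-2-enedial | CC(C)(C)[Si](C)(C)OC/C(C=O)=C/[C@H](O[Si](CC)(CC)CC)[C@@H](C=O)C(C)C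
F4 | step 6 | (4S,5R,6R)-2-{[(tert-butyldimethylsilyl)oxy]methyl}-6-hydroxy-5-(propan-2-yl)-4-[(triethylsilyl)oxy]cyclohex-2-en-1-one | O[C@H]1C(=O)C(CO[Si](C)(C)C(C)(C)C)=C[C@H](O[Si](CC)(CC)CC)[C@@H]1C(C)C
F5 | step 6 | C6 (2E)-4-[(tert-butyldimethylsilyl)oxy]-2-methylbut-2-enoate of F4 | C/C(=C\CO[Si](C)(C)C(C)(C)C)C(=O)O[C@H]1C(=O)C(CO[Si](C)(C)C(C)(C)C)=C[C@H](O[Si](CC)(CC)CC)[C@@H]1C(C)C
F6 | step 6 | C4 alcohol from F5 (analogue of 25 with free 4-hydroxyl) | C/C(=C\CO[Si](C)(C)C(C)(C)C)C(=O)O[C@H]1C(=O)C(CO[Si](C)(C)C(C)(C)C)=C[C@H](O)[C@@H]1C(C)C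
F7 | step 7 | 3-{[(tert-butyldimethylsilyl)oxy]methyl}-4-oxo-6-(propan-2-yl)cyclohex-2-en-1-yl 2-methylpropanoate, ester and isopropyl cis (C6 methylene enone) | C1C(=O)C(CO[Si](C)(C)C(C)(C)C)=C[C@H](OC(=O)C(C)C)[C@@H]1C(C)C
F8 | step 2 | (E)-4,4,5,5-tetramethyl-2-(3-methylbut-1-en-1-yl)-1,3,2-dioxaborolane | CC(C)/C=C/B1OC(C)(C)C(C)(C)O1
F9 | step 2 | (E)-4,4,5,5-tetramethyl-2-(4-methylpent-2-en-1-yl)-1,3,2-dioxaborolane | CC(C)/C=C/CB1OC(C)(C)C(C)(C)O1
F10 | step 2 | pinacol boronate (O-boryl) adduct of 10 | CC(C)(C)[Si](C)(C)OCC#C[C@H](OB1OC(C)(C)C(C)(C)O1)[C@@H](C=C)C(C)C
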